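The flask was to be read at 20 min, and I had two earlier runs to go on, both charged with the flask's acid, with the flask's substrate lying between theirs.

| flask | substrate | acid | remark | time |
|---|---|---|---|---|
| dawn | 0.034 M | 0.15 mM | run made earlier |  |
| autumn | 0.075 M | 0.15 mM | run made earlier |  |
| flask | 0.050 M | 0.150 mM |  | 20 min |

| run | time / min | substrate / % | target / % |
|---|---|---|---|
| dawn | 1.50 | 93.7 | 6.4 |
| dawn | 3.00 | 87.7 | 11.7 |
| dawn | 6.00 | 76.4 | 23.0 |
| dawn | 10.0 | 62.9 | 36.1 |
| dawn | 20.0 | 39.1 | 61.6 |
| autumn | 4.00 | 83.7 | 17.5 |
| autumn | 8.00 | 68.4 | 31.8 |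
| autumn | 12.0 | 55.5 | 45.1 |
| autumn | 15.0 | 47.0 | 53.3 |
| autumn | 20.0 | 35.8 | 64.4 |

(standard deviation of a reading: 0.5 percentage points)

- acid is the free proton; pH is minus the decimal logarithm of its molar concentration

* part of the substrate that has reacted at 20 min
* pH of the solution at 20 min

At 20 min, the readings gave 60.9 % of the substrate reacted in the dawn run, with less substrate, and 64.2 % in the autumn run, with more. Taking the part reacted to rise with charge at equal acid, I used these as my bounds from below and above.

To tighten them I read κ, the pseudo-first-order constant of a run up to a given time: the natural logarithm of substrate charged over substrate left, divided by that time. Dawn read 0.0470 min⁻¹ and autumn 0.0514 min⁻¹. Interpolating straight in charge gave the flask κ = 0.0487 min⁻¹, so I expected 62.2 % reacted. Neither earlier run measured the acid, so I reckoned no pH of my own.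

The forecast gave 62.3 % and a pH of 3.75, on the ground that “the target accelerates the reaction”, and its conversion stood inside my bracket.

The flask gave 62.3 %, also inside my bracket, and a pH of 3.73.

    substrate + acid → weak acid + acid + target (k = 4.70 M⁻¹ s⁻¹)
    weak acid ⇌ conjugate base + acid, settled at all times (K = 2.50 × 10⁻⁷ M)
    substrate → weak acid + target (k = 3.70 × 10⁻⁶ s⁻¹)
    weak acid → by-product carried off (k = 2.80 × 10⁻⁴ s⁻¹)

The flask's own substrate gave κ = 0.0488 min⁻¹. Carried to the neighbour flask left until 50 min, my κ gave 91.2 % reacted, and that flask stood at 92.3 %. In the flask, the step through acid, taken by itself with the other concentrations as charged, gave substrate a half-life of 16 min, far shorter than the 52 h of the step without acid taken by itself. At 20.0 min in the flask, the step through acid was using substrate 230 times as fast as the step without it.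

The earlier runs and the new flask are simulated for an exercise.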